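**Retrosynthetic overview**
1. Kanzonol L ⇒ olefin cross-metathesis (allyl to prenyl) of a 6,8-diallyl isoflavone ⇒ double aromatic Claisen rearrangement of the 5,7-bis(allyl ether). All ring A olefins are installed after the oxidative step.
2. The pyran C=C on ring B ⇒ DDQ dehydrogenation of the chroman. The ring passes through the thallium chemistry in its saturated form.
3. Ring C ⇒ acid cyclisation of a β-keto acetal ⇒ Tl(NO3)3 1,2-aryl shift of a 2'-hydroxychalcone.
4. Key C–C bond (the later C2–C3 of ring C) ⇒ Claisen–Schmidt aldol condensation of a ring A acetophenone with a ring B chroman-8-carbaldehyde.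
5. Ring order: the dimethylpyran ring forms first, by propargyl ether Claisen and electrocyclisation on 2,4-dihydroxybenzaldehyde, where the blocked ortho carbon fixes the regiochemistry. Ring C forms second.

**Assumption:** Kanzonol L has no stereocentre and no stereogenic double bond, so it is achiral and no enantiomer has to be selected. The stereocentres of 9 and 11 are racemic and are erased later.

**Step 1**
Reactants: 1 2,4-dihydroxybenzaldehyde
Product: 2 2-hydroxy-4-(methoxymethoxy)benzaldehyde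
Conditions: MOMCl (1.1 equiv), K2CO3 (1.5 equiv), acetone, 0 °C to rt
Reagents that add atoms: chloromethyl methyl ether (MOMCl), COCCl
Why: Williamson-type O-alkylation goes selectively to the free, more acidic 4-OH because the 2-OH is held in a hydrogen bond to the formyl group.

**Step 2**
Reactants: 2 2-hydroxy-4-(methoxymethoxy)benzaldehyde
Product: 3 4-(methoxymethoxy)-2-[(2-methylbut-3-yn-2-yl)oxy]benzaldehyde
Conditions: 3-chloro-3-methylbut-1-yne (2 equiv), K2CO3 (2 equiv), CuI (10 mol %), DMF, 65 °C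
Reagents that add atoms: 3-chloro-3-methylbut-1-yne, CC(C)(Cl)C#C
Why: Copper-catalysed O-propargylation of the only free phenol makes the tertiary aryl propargyl ether, and the MOM ether and aldehyde are inert to carbonate.

**Step 3**
Reactants: 3 4-(methoxymethoxy)-2-[(2-methylbut-3-yn-2-yl)oxy]benzaldehyde
Product: 5 5-(methoxymethoxy)-2,2-dimethyl-2H-chromene-8-carbaldehyde, via allenylphenol 4 (not isolated)
Conditions: 1,2-dichlorobenzene, 180 °C, N2, 3 h
Reagents that add atoms: none
Why: The aromatic propargyl Claisen rearrangement can only reach C3 because the other ortho carbon carries the formyl group, and allenylphenol 4 then closes by 1,5-hydrogen shift and oxa-6π electrocyclisation, which places the pyran oxygen next to the future C1'.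

**Step 4**
Reactants: 5 5-(methoxymethoxy)-2,2-dimethyl-2H-chromene-8-carbaldehyde
Product: 6 5-(methoxymethoxy)-2,2-dimethylchromane-8-carbaldehyde
Conditions: H2 (1 atm, stopped after 1 equiv), 5% Pd/C, EtOAc, rt
Reagents that add atoms: none
Why: Catalytic hydrogenation saturates the cis-styrenyl olefin much faster than it touches the electron-rich aryl aldehyde in EtOAc, and this masks the olefin that trivalent thallium would otherwise attack in step 7.

**Step 5**
Reactants: 7 2,4,6-trihydroxyacetophenone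
Product: 8 1-[2,4-bis(benzyloxy)-6-hydroxyphenyl]ethanone
Conditions: BnBr (2.05 equiv), K2CO3 (2.2 equiv), DMF, rt to 60 °C
Reagents that add atoms: benzyl bromide, BrCc1ccccc1
Why: Williamson benzylation stops at the dibenzyl ether because the last ortho-OH is strongly chelated to the ketone and is far less nucleophilic.

**Step 6 (key step)**
Reactants: 8 1-[2,4-bis(benzyloxy)-6-hydroxyphenyl]ethanone; 6 5-(methoxymethoxy)-2,2-dimethylchromane-8-carbaldehyde
Product: 10 (E)-1-[2,4-bis(benzyloxy)-6-hydroxyphenyl]-3-[5-(methoxymethoxy)-2,2-dimethylchroman-8-yl]prop-2-en-1-one, via aldol adduct 9 (not isolated)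
Conditions: KOH (50% aq, excess), EtOH, rt, 48 h; then cold dilute HCl to pH 5
Reagents that add atoms: none
Why: In this Claisen–Schmidt aldol condensation the enolate of methyl ketone 8 adds to the non-enolisable aldehyde 6, and aldol 9 loses water by E1cB to the conjugated E-enone, which erases the racemic carbinol centre of 9.

**Step 7**
Reactants: 10 (E)-1-[2,4-bis(benzyloxy)-6-hydroxyphenyl]-3-[5-(methoxymethoxy)-2,2-dimethylchroman-8-yl]prop-2-en-1-one
Product: 11 1-[2,4-bis(benzyloxy)-6-hydroxyphenyl]-3,3-dimethoxy-2-[5-(methoxymethoxy)-2,2-dimethylchroman-8-yl]propan-1-one (racemic)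
Conditions: Tl(NO3)3·3H2O (1.1 equiv), MeOH–HC(OMe)3 (solvent), rt, 2–4 h
Reagents that add atoms: methanol, CO
Why: In this oxidative 1,2-aryl migration of a 2'-hydroxychalcone by trivalent thallium, methoxythallation of the only olefin present is followed by migration of the electron-rich ring B (ortho and para oxygen) with loss of monovalent thallium, and the new stereocentre is racemic and disappears in step 8.

**Step 8**
Reactants: 11 1-[2,4-bis(benzyloxy)-6-hydroxyphenyl]-3,3-dimethoxy-2-[5-(methoxymethoxy)-2,2-dimethylchroman-8-yl]propan-1-one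
Product: 12 5,7-bis(benzyloxy)-3-(5-hydroxy-2,2-dimethylchroman-8-yl)-4H-chromen-4-one
Conditions: 10% aq HCl, MeOH, reflux, 2–3 h
Reagents that add atoms: none
Why: In this acid-catalysed transacetalisation and elimination the chelated phenol captures the oxocarbenium ion and loss of methanol aromatises ring C, while the same acid hydrolyses the MOM acetal and leaves the benzyl ethers intact.

**Step 9**
Reactants: 12 5,7-bis(benzyloxy)-3-(5-hydroxy-2,2-dimethylchroman-8-yl)-4H-chromen-4-one
Product: 13 5,7-bis(benzyloxy)-3-[5-(methoxymethoxy)-2,2-dimethylchroman-8-yl]-4H-chromen-4-one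
Conditions: MOMCl (1.5 equiv), K2CO3 (2 equiv), acetone, rt
Reagents that add atoms: chloromethyl methyl ether (MOMCl), COCCl
Why: Williamson-type protection of the single free phenol keeps the ring B hydroxyl distinct from the ring A hydroxyls released in the next step.

**Step 10**
Reactants: 13 5,7-bis(benzyloxy)-3-[5-(methoxymethoxy)-2,2-dimethylchroman-8-yl]-4H-chromen-4-one
Product: 14 5,7-dihydroxy-3-[5-(methoxymethoxy)-2,2-dimethylchroman-8-yl]-4H-chromen-4-one
Conditions: H2 (1 atm), 10% Pd/C, THF–MeOH, rt, monitored by TLC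
Reagents that add atoms: none
Why: Hydrogenolysis cleaves both aryl benzyl ethers under neutral conditions that spare the MOM ether, the chroman and, if stopped at full debenzylation, the C2–C3 olefin of the isoflavone.

**Step 11**
Reactants: 14 5,7-dihydroxy-3-[5-(methoxymethoxy)-2,2-dimethylchroman-8-yl]-4H-chromen-4-one
Product: 15 3-[5-(methoxymethoxy)-2,2-dimethylchroman-8-yl]-4-oxo-4H-chromene-5,7-diyl diacetate
Conditions: Ac2O (4 equiv), pyridine, DMAP (cat.), rt
Reagents that add atoms: acetic anhydride, CC(=O)OC(C)=O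
Why: DMAP-catalysed O-acetylation also covers the chelated 5-OH, so no free phenol is exposed to the quinone oxidant of step 12.

**Step 12**
Reactants: 15 3-[5-(methoxymethoxy)-2,2-dimethylchroman-8-yl]-4-oxo-4H-chromene-5,7-diyl diacetate
Product: 16 3-[5-(methoxymethoxy)-2,2-dimethyl-2H-chromen-8-yl]-4-oxo-4H-chromene-5,7-diyl diacetate
Conditions: DDQ (2.5 equiv), dry 1,4-dioxane, reflux, 8–16 h
Reagents that add atoms: none
Why: DDQ dehydrogenation abstracts hydride from the benzylic C4 of the chroman, whose cation is stabilised by two ortho oxygen substituents, and proton loss from C3 gives the 2,2-dimethylchromene, while acetates, MOM ether and chromone are inert.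

**Step 13**
Reactants: 16 3-[5-(methoxymethoxy)-2,2-dimethyl-2H-chromen-8-yl]-4-oxo-4H-chromene-5,7-diyl diacetate
Product: 17 5,7-dihydroxy-3-[5-(methoxymethoxy)-2,2-dimethyl-2H-chromen-8-yl]-4H-chromen-4-one
Conditions: K2CO3 (cat.), MeOH–THF, 0 °C to rt, 1 h
Reagents that add atoms: none
Why: Base-catalysed transesterification removes the activated aryl acetates within minutes under conditions too mild to open ring C or affect the MOM ether and the chromene.

**Step 14**
Reactants: 17 5,7-dihydroxy-3-[5-(methoxymethoxy)-2,2-dimethyl-2H-chromen-8-yl]-4H-chromen-4-one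
Product: 18 5,7-bis(allyloxy)-3-[5-(methoxymethoxy)-2,2-dimethyl-2H-chromen-8-yl]-4H-chromen-4-one
Conditions: allyl bromide (3 equiv), K2CO3 (4 equiv), DMF, 60 °C
Reagents that add atoms: allyl bromide, C=CCBr
Why: Double Williamson O-allylation works because the reactive allylic halide in warm DMF also alkylates the chelated 5-OH, and the ring B oxygen is blocked as its MOM ether.

**Step 15**
Reactants: 18 5,7-bis(allyloxy)-3-[5-(methoxymethoxy)-2,2-dimethyl-2H-chromen-8-yl]-4H-chromen-4-one
Product: 20 6,8-diallyl-5,7-dihydroxy-3-[5-(methoxymethoxy)-2,2-dimethyl-2H-chromen-8-yl]-4H-chromen-4-one, via mono-Claisen phenol 19 (not isolated)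
Conditions: N,N-diethylaniline, 205 °C, sealed tube, Ar, 4 h
Reagents that add atoms: none
Why: In this double aromatic Claisen rearrangement the 5-O-allyl group can only reach C6, the 7-O-allyl group then takes C8, and because an unsubstituted allyl group looks the same after an ortho or a para (Claisen–Cope) shift, every pathway converges on the 6,8-diallyl compound.

**Step 16**
Reactants: 20 6,8-diallyl-5,7-dihydroxy-3-[5-(methoxymethoxy)-2,2-dimethyl-2H-chromen-8-yl]-4H-chromen-4-one
Product: 21 6,8-diallyl-5,7-dihydroxy-3-(5-hydroxy-2,2-dimethyl-2H-chromen-8-yl)-4H-chromen-4-one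
Conditions: 2 M aq HCl–MeOH–THF, 50 °C, 1–2 h
Reagents that add atoms: none
Why: Acid hydrolysis of the MOM acetal is done at this stage because terminal allyl groups, unlike prenyl groups next to phenols, are not protonated by dilute acid and cannot cyclise to chromans.

**Step 17**
Reactants: 21 6,8-diallyl-5,7-dihydroxy-3-(5-hydroxy-2,2-dimethyl-2H-chromen-8-yl)-4H-chromen-4-one
Product: 22 Kanzonol L, 5,7-dihydroxy-3-(5-hydroxy-2,2-dimethyl-2H-chromen-8-yl)-6,8-bis(3-methylbut-2-en-1-yl)-4H-chromen-4-one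
Conditions: second-generation Grubbs catalyst (2 × 5 mol %), 2-methylbut-2-ene–CH2Cl2 (1:1), 40 °C, sealed tube, 12 h
Reagents that add atoms: 2-methylbut-2-ene, CC=C(C)C
Why: Olefin cross-metathesis with a large excess of 2-methylbut-2-ene turns both terminal allyl groups into prenyl groups under neutral conditions that tolerate free phenols, and the chromene olefin stays out of the reaction because it is internal and flanked by a quaternary carbon.

**Compound list**
1 | 2,4-dihydroxybenzaldehyde | O=Cc1ccc(O)cc1O | starting material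
2 | 2-hydroxy-4-(methoxymethoxy)benzaldehyde | O=Cc1ccc(OCOC)cc1O | intermediate
3 | 4-(methoxymethoxy)-2-[(2-methylbut-3-yn-2-yl)oxy]benzaldehyde | O=Cc1ccc(OCOC)cc1OC(C)(C)C#C | intermediate
4 | allenylphenol, 2-hydroxy-4-(methoxymethoxy)-3-(3-methylbuta-1,2-dien-1-yl)benzaldehyde (not isolated) | O=Cc1ccc(OCOC)c(C=C=C(C)C)c1O | intermediate
5 | 5-(methoxymethoxy)-2,2-dimethyl-2H-chromene-8-carbaldehyde | O=Cc1ccc(OCOC)c2C=CC(C)(C)Oc12 | intermediate
6 | 5-(methoxymethoxy)-2,2-dimethylchromane-8-carbaldehyde | O=Cc1ccc(OCOC)c2CCC(C)(C)Oc12 | intermediate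
7 | 2,4,6-trihydroxyacetophenone | CC(=O)c1c(O)cc(O)cc1O | starting material
8 | 1-[2,4-bis(benzyloxy)-6-hydroxyphenyl]ethanone | CC(=O)c1c(O)cc(OCc2ccccc2)cc1OCc1ccccc1 | intermediate
9 | aldol adduct, 1-[2,4-bis(benzyloxy)-6-hydroxyphenyl]-3-hydroxy-3-[5-(methoxymethoxy)-2,2-dimethylchroman-8-yl]propan-1-one (racemic, not isolated) | O=C(CC(O)c1ccc(OCOC)c2CCC(C)(C)Oc12)c1c(O)cc(OCc2ccccc2)cc1OCc1ccccc1 | intermediate
10 | (E)-1-[2,4-bis(benzyloxy)-6-hydroxyphenyl]-3-[5-(methoxymethoxy)-2,2-dimethylchroman-8-yl]prop-2-en-1-one | O=C(/C=C/c1ccc(OCOC)c2CCC(C)(C)Oc12)c1c(O)cc(OCc2ccccc2)cc1OCc1ccccc1 | intermediate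
11 | 1-[2,4-bis(benzyloxy)-6-hydroxyphenyl]-3,3-dimethoxy-2-[5-(methoxymethoxy)-2,2-dimethylchroman-8-yl]propan-1-one (racemic) | COC(OC)C(C(=O)c1c(O)cc(OCc2ccccc2)cc1OCc1ccccc1)c1ccc(OCOC)c2CCC(C)(C)Oc12 | intermediate
12 | 5,7-bis(benzyloxy)-3-(5-hydroxy-2,2-dimethylchroman-8-yl)-4H-chromen-4-one | O=c1c(-c2ccc(O)c3CCC(C)(C)Oc23)coc2cc(OCc3ccccc3)cc(OCc3ccccc3)c12 | intermediate
13 | 5,7-bis(benzyloxy)-3-[5-(methoxymethoxy)-2,2-dimethylchroman-8-yl]-4H-chromen-4-one | O=c1c(-c2ccc(OCOC)c3CCC(C)(C)Oc23)coc2cc(OCc3ccccc3)cc(OCc3ccccc3)c12 | intermediate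
14 | 5,7-dihydroxy-3-[5-(methoxymethoxy)-2,2-dimethylchroman-8-yl]-4H-chromen-4-one | O=c1c(-c2ccc(OCOC)c3CCC(C)(C)Oc23)coc2cc(O)cc(O)c12 | intermediate
15 | 3-[5-(methoxymethoxy)-2,2-dimethylchroman-8-yl]-4-oxo-4H-chromene-5,7-diyl diacetate | CC(=O)Oc1cc(OC(C)=O)c2c(=O)c(-c3ccc(OCOC)c4CCC(C)(C)Oc34)coc2c1 | intermediate
16 | 3-[5-(methoxymethoxy)-2,2-dimethyl-2H-chromen-8-yl]-4-oxo-4H-chromene-5,7-diyl diacetate | CC(=O)Oc1cc(OC(C)=O)c2c(=O)c(-c3ccc(OCOC)c4C=CC(C)(C)Oc34)coc2c1 | intermediate
17 | 5,7-dihydroxy-3-[5-(methoxymethoxy)-2,2-dimethyl-2H-chromen-8-yl]-4H-chromen-4-one | O=c1c(-c2ccc(OCOC)c3C=CC(C)(C)Oc23)coc2cc(O)cc(O)c12 | intermediate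
18 | 5,7-bis(allyloxy)-3-[5-(methoxymethoxy)-2,2-dimethyl-2H-chromen-8-yl]-4H-chromen-4-one | C=CCOc1cc(OCC=C)c2c(=O)c(-c3ccc(OCOC)c4C=CC(C)(C)Oc34)coc2c1 | intermediate
19 | mono-Claisen phenol, 6-allyl-7-(allyloxy)-5-hydroxy-3-[5-(methoxymethoxy)-2,2-dimethyl-2H-chromen-8-yl]-4H-chromen-4-one (not isolated) | C=CCOc1cc2occ(-c3ccc(OCOC)c4C=CC(C)(C)Oc34)c(=O)c2c(O)c1CC=C | intermediate
20 | 6,8-diallyl-5,7-dihydroxy-3-[5-(methoxymethoxy)-2,2-dimethyl-2H-chromen-8-yl]-4H-chromen-4-one | C=CCc1c(O)c(CC=C)c2occ(-c3ccc(OCOC)c4C=CC(C)(C)Oc34)c(=O)c2c1O | intermediate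
21 | 6,8-diallyl-5,7-dihydroxy-3-(5-hydroxy-2,2-dimethyl-2H-chromen-8-yl)-4H-chromen-4-one | C=CCc1c(O)c(CC=C)c2occ(-c3ccc(O)c4C=CC(C)(C)Oc34)c(=O)c2c1O | intermediate
22 | Kanzonol L (achiral) | CC(C)=CCc1c(O)c(CC=C(C)C)c2occ(-c3ccc(O)c4c3OC(C)(C)C=C4)c(=O)c2c1O | target

**Total step count:** 17.
**Longest linear sequence:** 16 steps, from 1 through steps 1–4 and 6–17. The branch from 7 adds step 5.

**The three steps most likely to fail**

**Step 7 (oxidative aryl shift).** Over-oxidation of the electron-rich rings, or early loss of the MOM group in the nitric acid that forms, can lower the yield.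
- The fallback leaves the route at chalcone 10.
- Intramolecular oxa-Michael addition (NaOAc, EtOH, reflux) closes it to the racemic flavanone 5,7-bis(benzyloxy)-2-[5-(methoxymethoxy)-2,2-dimethylchroman-8-yl]chroman-4-one F1.
- A thallium-free 2,3-aryl shift with the trivalent iodine reagent PhI(OH)OTs (MeCN, reflux) follows.
- A short HCl/MeOH treatment then completes the loss of the MOM group and rejoins the route at isoflavone 12.

**Step 12 (DDQ dehydrogenation).** Hydride abstraction can be slow, and charge-transfer tars can form.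
- The fallback sets out from diacetate 15 and replaces hydride abstraction by a radical halogenation and elimination pair.
- Wohl–Ziegler bromination (NBS, AIBN, PhCF3, 80 °C) at the same benzylic carbon gives the racemic bromide 3-[4-bromo-5-(methoxymethoxy)-2,2-dimethylchroman-8-yl]-4-oxo-4H-chromene-5,7-diyl diacetate F2.
- E2 elimination with DBU (toluene, 60 °C) rejoins the route at chromene 16.

**Step 15 (double Claisen rearrangement).** The second shift can be incomplete, or the o-allylphenols can cyclise at 205 °C.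
- The fallback sets out from diol 17, avoids the 5-O-allyl ether and installs the allyl groups one at a time through the 7-oxygen.
- Allyl bromide (1.05 equiv), K2CO3, acetone, reflux alkylates only the acidic 7-OH and gives 7-(allyloxy)-5-hydroxy-3-[5-(methoxymethoxy)-2,2-dimethyl-2H-chromen-8-yl]-4H-chromen-4-one F3.
- Ortho-Claisen rearrangement (N,N-diethylaniline, 200 °C) gives 8-allyl-5,7-dihydroxy-3-[5-(methoxymethoxy)-2,2-dimethyl-2H-chromen-8-yl]-4H-chromen-4-one F4.
- A second selective 7-O-allylation gives 8-allyl-7-(allyloxy)-5-hydroxy-3-[5-(methoxymethoxy)-2,2-dimethyl-2H-chromen-8-yl]-4H-chromen-4-one F5.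
- The only free ortho carbon of F5 is C6, so a second Claisen rearrangement rejoins the route at 20.

**Further compounds**
F1 | step 7 | 5,7-bis(benzyloxy)-2-[5-(methoxymethoxy)-2,2-dimethylchroman-8-yl]chroman-4-one (racemic) | O=C1CC(c2ccc(OCOC)c3CCC(C)(C)Oc23)Oc2cc(OCc3ccccc3)cc(OCc3ccccc3)c12
F2 | step 12 | 3-[4-bromo-5-(methoxymethoxy)-2,2-dimethylchroman-8-yl]-4-oxo-4H-chromene-5,7-diyl diacetate (racemic) | CC(=O)Oc1cc(OC(C)=O)c2c(=O)c(-c3ccc(OCOC)c4C(Br)CC(C)(C)Oc34)coc2c1
F3 | step 15 | 7-(allyloxy)-5-hydroxy-3-[5-(methoxymethoxy)-2,2-dimethyl-2H-chromen-8-yl]-4H-chromen-4-one | C=CCOc1cc(O)c2c(=O)c(-c3ccc(OCOC)c4C=CC(C)(C)Oc34)coc2c1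
F4 | step 15 | 8-allyl-5,7-dihydroxy-3-[5-(methoxymethoxy)-2,2-dimethyl-2H-chromen-8-yl]-4H-chromen-4-one | C=CCc1c(O)cc(O)c2c(=O)c(-c3ccc(OCOC)c4C=CC(C)(C)Oc34)coc12
F5 | step 15 | 8-allyl-7-(allyloxy)-5-hydroxy-3-[5-(methoxymethoxy)-2,2-dimethyl-2H-chromen-8-yl]-4H-chromen-4-one | C=CCOc1cc(O)c2c(=O)c(-c3ccc(OCOC)c4C=CC(C)(C)Oc34)coc2c1CC=C
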